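**Retrosynthetic overview**
1. Target 8 ⇒ its 8-methoxy regioisomer 6: the pyranone O1–C2 bond is re-formed to the other ortho-phenol oxygen (C–O bond, thermodynamic control, via open-chain enaminone 7).
2. 6 ⇒ deoxybenzoin 5: O1–C2 ring closure, with C2 supplied by DMF in the same pot.
3. 5 ⇒ iretol 4 + arylacetic acid 3: Friedel–Crafts C-acylation (C4–C4a).
4. 3 ⇒ 2,3,4,5-tetramethoxytoluene 1: benzylic carboxylation with CO2.
5. Ring order: rings A and B are bought intact (4 and 1); ring C is the only ring formed, closed kinetically in step 2 and re-closed in step 3.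

Assumption: the target has no stereocentre, so it is made as the single achiral compound of the SMILES; material from step 2 that closes through the other hydroxyl is carried on unseparated.

**Step 1**
Reactants: 1 2,3,4,5-tetramethoxytoluene (commercial)
Product: 3 2-(2,3,4,5-tetramethoxyphenyl)acetic acid, via benzylpotassium 2 (not isolated)
Conditions: n-BuLi, KOt-Bu, TMP(H), THF, −78 °C; then CO2, −78 °C to rt; aq. HCl
Reagents that add atoms: carbon dioxide, O=C=O
Why: Lateral (benzylic) metalation by the mixed Li/K amide base, which equilibrates any ring-metalated species to the delocalised, OMe-coordinated benzylpotassium, is followed by carboxylation with CO2, a standard route from methoxytoluenes to arylacetic acids.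

**Step 2**
Reactants: 3 2-(2,3,4,5-tetramethoxyphenyl)acetic acid, 4 iretol (2-methoxybenzene-1,3,5-triol, commercial)
Product: 6 5,7-dihydroxy-8-methoxy-3-(2,3,4,5-tetramethoxyphenyl)-4H-chromen-4-one, via deoxybenzoin 5 (not isolated)
Conditions: BF3·OEt2 (solvent), 85 °C; then DMF, MsCl, 70 °C; aq. NaOAc
Reagents that add atoms: N,N-dimethylformamide, CN(C)C=O
Why: BF3-mediated Friedel–Crafts C-acylation at either of the two equivalent ring CH positions of 4 gives 5 as its O,O-difluoroboron chelate, whose methylene is formylated by the Vilsmeier-type reagent from DMF and MsCl and closed by oxa-Michael addition–elimination of the unchelated ortho-hydroxyl (the one next to OMe), so the kinetic 8-methoxy pyranone is expected as the main isomer, and any closure through the other hydroxyl is harmless because step 3 re-forms this C–O bond.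

**Step 3**
Reactants: 6 5,7-dihydroxy-8-methoxy-3-(2,3,4,5-tetramethoxyphenyl)-4H-chromen-4-one (crude from step 2)
Product: 8 Irisjaponin A (5,7-dihydroxy-6-methoxy-3-(2,3,4,5-tetramethoxyphenyl)-4H-chromen-4-one), via ring-opened pyrrolidine enaminone 7 (not isolated)
Conditions: pyrrolidine (20 mol %), AcOH (20 mol %), EtOH, 70 °C, Ar
Reagents that add atoms: none
Why: Proposed new method: covalent secondary-amine catalysis of a pyranone oxygen transposition, in which pyrrolidine adds to C2 of the 5-OH-activated chromenone (aza-Michael), retro-oxa-Michael expels the C8a phenol to give enaminone 7 whose ketone is flanked by both ortho-hydroxyls, and either hydroxyl re-adds to the enaminone carbon with loss of pyrrolidine (AcOH shuttling protons), so the two regioisomers interconvert and funnel to the more stable 6-methoxy isomer 8 (OMe between two hydroxyls, O1 next to unsubstituted C8–H) without the deformylation that hydroxide can cause; the closest known reaction types are the alkali-induced ring isomerisation of 5,7-dihydroxy-8-methoxyisoflavones to their 6-methoxy isomers (Wessely–Moser type) and the reversible opening of chromones by secondary amines to 2-hydroxyaryl enaminones that reclose with acid.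

**Compound list**
1 | 2,3,4,5-tetramethoxytoluene (1,2,3,4-tetramethoxy-5-methylbenzene) | COc1cc(C)c(OC)c(OC)c1OC | starting material
2 | (2,3,4,5-tetramethoxybenzyl)potassium (benzylpotassium) | COc1cc(C[K])c(OC)c(OC)c1OC | intermediate
3 | 2-(2,3,4,5-tetramethoxyphenyl)acetic acid | COc1cc(CC(=O)O)c(OC)c(OC)c1OC | intermediate
4 | iretol (2-methoxybenzene-1,3,5-triol) | COc1c(O)cc(O)cc1O | starting material
5 | 2-(2,3,4,5-tetramethoxyphenyl)-1-(2,4,6-trihydroxy-3-methoxyphenyl)ethan-1-one (deoxybenzoin, held in the flask as its O,O-difluoroboron chelate) | COc1cc(CC(=O)c2c(O)cc(O)c(OC)c2O)c(OC)c(OC)c1OC | intermediate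
6 | 5,7-dihydroxy-8-methoxy-3-(2,3,4,5-tetramethoxyphenyl)-4H-chromen-4-one | COc1cc(-c2coc3c(OC)c(O)cc(O)c3c2=O)c(OC)c(OC)c1OC | intermediate
7 | (E)-2-(2,3,4,5-tetramethoxyphenyl)-3-(pyrrolidin-1-yl)-1-(2,4,6-trihydroxy-3-methoxyphenyl)prop-2-en-1-one (ring-opened pyrrolidine enaminone; the alkene geometry has no consequence) | COc1cc(/C(=C\N2CCCC2)C(=O)c2c(O)cc(O)c(OC)c2O)c(OC)c(OC)c1OC | intermediate
8 | Irisjaponin A (5,7-dihydroxy-6-methoxy-3-(2,3,4,5-tetramethoxyphenyl)-4H-chromen-4-one) | COc1cc(-c2coc3cc(O)c(OC)c(O)c3c2=O)c(OC)c(OC)c1OC | target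

**Totals**
Total step count: 3. Longest linear sequence: 3 (1 → 3 → 6 → 8).

**Steps most likely to fail, with fallbacks**

Step 3 (proposed new step). Risks: slow amine addition to the phenol-rich chromenone, or an equilibrium that does not lie fully on the side of 8. The fallback sets out from 6 and comes back at 8 and uses the classical stoichiometric alkaline ring isomerisation in place of covalent amine catalysis. Compound 6 is warmed briefly in degassed dilute aq. K2CO3 (or 0.5 M KOH in MeOH) at 60 °C under Ar. Hydroxide adds at C2 and the pyranone opens reversibly to the open-chain hydroxymethylene ketone (Z)-3-hydroxy-2-(2,3,4,5-tetramethoxyphenyl)-1-(2,4,6-trihydroxy-3-methoxyphenyl)prop-2-en-1-one F4 (as its potassium salt). This recloses through the other phenoxide, and acidification with dilute HCl gives 8. Unchanged 6 is separated by chromatography and resubmitted.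

Step 1. Risk: competing ring metalation at C6–H or incomplete benzylic metalation. The fallback sets out from 1 and comes back at 3 and replaces the anionic carboxylation by oxidative side-chain functionalisation and one-carbon homologation. The methyl group is oxidised with 2-iodoxybenzoic acid (DMSO, 85 °C) to 2,3,4,5-tetramethoxybenzaldehyde F1. Van Leusen reductive cyanation (TosMIC, KOt-Bu, DME, −30 °C to rt, then MeOH, reflux) gives 2-(2,3,4,5-tetramethoxyphenyl)acetonitrile F2. Alkaline hydrolysis (KOH, aq. EtOH, reflux; then HCl) delivers acid 3.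

Step 2. Risk: the one-pot formylative closure is unclean on this electron-rich substrate (ring formylation, O-sulfonylation). The fallback sets out from 3 and 4 and comes back at 6 and decouples the C–C acylation from the C–O closure in a stepwise, Lewis-acid-free ring formation. The acylation is run alone (BF3·OEt2, 85 °C, aqueous work-up) and deoxybenzoin 5 is isolated. Compound 5 is aminomethylenated with DMF dimethyl acetal (THF, 60 °C) to (E)-3-(dimethylamino)-2-(2,3,4,5-tetramethoxyphenyl)-1-(2,4,6-trihydroxy-3-methoxyphenyl)prop-2-en-1-one F3. This is closed by warming in AcOH to give 6, which enters step 3 as before.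

**Further compounds**
F1 | step 1 | 2,3,4,5-tetramethoxybenzaldehyde | COc1cc(C=O)c(OC)c(OC)c1OC
F2 | step 1 | 2-(2,3,4,5-tetramethoxyphenyl)acetonitrile | COc1cc(CC#N)c(OC)c(OC)c1OC
F3 | step 2 | (E)-3-(dimethylamino)-2-(2,3,4,5-tetramethoxyphenyl)-1-(2,4,6-trihydroxy-3-methoxyphenyl)prop-2-en-1-one | COc1cc(/C(=C\N(C)C)C(=O)c2c(O)cc(O)c(OC)c2O)c(OC)c(OC)c1OC
F4 | step 3 | (Z)-3-hydroxy-2-(2,3,4,5-tetramethoxyphenyl)-1-(2,4,6-trihydroxy-3-methoxyphenyl)prop-2-en-1-one | COc1cc(/C(=C/O)C(=O)c2c(O)cc(O)c(OC)c2O)c(OC)c(OC)c1OC
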